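**Two losses.** Counted by the D in each, [D] + [Z] + [J] + [X] stays at the charge in this closed flask, with L counted inside J. So what J lacks is either still on its way through D and Z, or lost to X.

| setting | eta | beta | Friday's | Tuesday's |
|---|---|---|---|---|
| D | 7 mM | 28 mM | 14 mM | 14 mM |
| remark | run made earlier | run made earlier |  |  |
| time |  |  | 12 d | 20 d |

- eta (time / d: J / %): 2.08: 25.5; 4.00: 43.8; 6.00: 59.7; 12.0: 80.6; 25.0: 90.2
- beta (time / d: J / %): 2.08: 21.1; 4.00: 36.2; 6.00: 47.1; 12.0: 65.6; 25.0: 73.4

(scatter of a reading: 0.5 percentage points)

* which of the two ends with the higher amount of J, in percent of the D charged ("neither" if they lie within 2 percentage points) (Friday's / Tuesday's / neither)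
* J at the end, in percent of the D charged, Friday's
* J at the end, in percent of the D charged, Tuesday's

- a species is counted by the D in it: one X counts as two
- amounts and yields of J count L too
- given per volume of solution although it is solid: L
- steps thought possible: D -> Z; Z -> J; L <-> J; 2 D -> X

**Fastest rung.** J in the beta run stands at 0.827 of J in the eta run at 2.08 d, and at 0.814 at 25.0 d, nearly the same ratio. So the split of D between Z and the second-order path to X reads as done before the first reading.

**Middle rung.** From 2.08 d to 12.0 d, the gap below the last reading shrinks by a factor 6.74 in the eta run and 6.71 in the beta run, though the charges differ. In logarithms, that gives a reading of the decade time, the time in which the Z still on its way to J falls by a factor 10: 12.0 d.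

**Slowest rung.** At 25.0 d, the decade time leaves 0.812 % of the gap open, so I put the final losses at 9.06 % for the eta run and 26.0 % for the beta run. The charge of Friday's and Tuesday's is the geometric middle of the two earlier charges, so for both flasks I take the geometric middle of the losses, 15.3 %. Friday's gets 1.00 decades and Tuesday's 1.67, so I reckon J at 76.3 % and 82.9 %.

**The forecast.** It names Tuesday's, with 73.5 % for Friday's and 81.3 % for Tuesday's, both below mine, and says Tuesday's wins “simply because it runs longer”.

**The result.** The flasks give 74.0 % for Friday's and 81.8 % for Tuesday's, so Tuesday's ends higher.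

    D → Z (k = 4.66 × 10⁻⁵ s⁻¹)
    Z → J (k = 2.07 × 10⁻⁶ s⁻¹)
    L ⇌ J, rate k3*(cs3 - [J]) while solid is left; crystals form when [J] > cs3 (solubility = 13.0 mM, k = 3.78 × 10⁻⁴ s⁻¹)
    2 D → X (k = 6.58 × 10⁻⁴ L mol⁻¹ s⁻¹)

**Two clocks.** In Tuesday's flask, the half-life of D by its path to Z alone is 0.17 d, and that of Z by its path to J alone is 3.9 d, 22.5 times as long: of these two steps, Z → J is the rate-limiting step. At 20.0 d, Tuesday's holds Z at 2.46 % beside J at 81.8 %, with D at 0 %. My decade time, read off the runs, leaves 2.13 % of the Z made still as Z in Tuesday's flask, and Tuesday's shows 2.92 %. The neighbour flask with 24 mM of D, over the same time, ends with J at 74.1 % and shows 2.91 %.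

The readings are simulated with constants of no real substance, noise included.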